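Percent of the J charged is my unit, and in that unit the ratio G/J is a plain reading with no fitted constant inside it.

| flask | J | L | temperature | remark | time |
|---|---|---|---|---|---|
| summer | 0.50 M | 0.30 M | −29 °C | run made earlier |  |
| dusk | 0.50 M | 1.2 M | −4 °C | run made earlier |  |
| theta | 0.50 M | 0.600 M | −25 °C |  | 6.0 d |
| alpha | 0.50 M | 0.600 M | −40 °C |  | 6.0 d |
| beta | 0.50 M | 0.600 M | 5 °C |  | 6.0 d |
| epsilon | 0.50 M | 0.600 M | −10 °C |  | 6.0 d |

- summer (time / d: G / %, J / %): 0.250: 2.4, 98.2; 0.833: 0, 98.3; 1.25: 2.1, 96.4; 2.08: 1.1, 96.0; 3.00: 2.2, 96.9; 4.00: 3.1, 92.8; 5.00: 4.5, 90.7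
- dusk (time / h: G / %, J / %): 5.00: 22.6, 68.8; 10.0: 35.2, 48.9; 20.0: 44.6, 29.5; 25.0: 45.1, 21.1; 30.0: 43.7, 18.8; 40.0: 43.3, 10.9

(scatter of a reading: 1 percentage point)

- the best flask by amount of G, in percent of the J charged; "all alike" if 1.5 percentage points covers them all (theta / alpha / beta / epsilon / all alike)
- amount of G at the end, in percent of the J charged, theta
- amount of G at the end, in percent of the J charged, alpha
- amount of G at the end, in percent of the J charged, beta
- amount of G at the end, in percent of the J charged, epsilon

- what was read earlier has a scatter of 1 percentage point, one standard deviation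

G is a mono adduct, so I take it that a second L consumes it. J then makes G at a rate proportional to [J][L] and G goes at a rate proportional to [G][L], so [L] cancels in their ratio. The dusk run flattens around 25.0 h, where G/J reads 2.14, with 1.51 and 2.32 at the readings on either side. I call the value of G/J at which G stops rising the stall ratio ρ, a selectivity factor; it is a reading, and it already contains whatever J is lost elsewhere.

The quotient ρJ/G then tells how many times faster G is made than used, and it runs the dusk film slowly. At 5.00 h it stands at 6.51, so G climbs fast. At 10.0 h it is 2.97, and the second addition is about to matter. At 25.0 h it reaches 1.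

The summer run ends at G/J 0.0496, so no cold run tests ρ, and I carry it over untested. For the timing, the slope of ln J per molar L is 23.0 times steeper in dusk than in summer. Spread log-linearly over temperature, that makes epsilon 0.471 of dusk's speed and beta 3.09 times it. With L at half of dusk's charge, epsilon reaches ρ at about 4.42 d and beta at about 0.674 d. Both are estimates reckoned on the charged L, and L falls on the way. Beta therefore arrives well inside 6.0 d and then loses G, while epsilon arrives near the end, so I commit to epsilon as best.

The forecast differs: beta best at 47%, epsilon 41%, theta 14%, alpha 1.1%, on the grounds that “beta runs nearly out of L and gives the most G, with epsilon close behind”.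

The flasks give epsilon as best at 41.6%, then beta 35.3%, theta 16.7% and alpha 1.80%.

    J + L → E + Z (k = 0.0180 M⁻¹ h⁻¹, Ea = 86.0 kJ mol⁻¹)
    J + L → G + Z (k = 0.170 M⁻¹ h⁻¹, Ea = 80.0 kJ mol⁻¹)
    L + G → Q + Z (k = 0.0710 M⁻¹ h⁻¹, Ea = 77.0 kJ mol⁻¹)
    2 J → D (k = 0.0340 M⁻¹ h⁻¹, Ea = 76.0 kJ mol⁻¹)
    L + E → Q + Z (k = 0.210 M⁻¹ h⁻¹, Ea = 53.0 kJ mol⁻¹)
    (constants at 5 °C)

In epsilon at 6.00 d, G is made 1.12 times faster than used, each step taken net, down from 5.11 at 1.27 d. My quotient ρJ/G gives 1.08 for epsilon at 6.00 d. In beta at 3.00 d the same quotient is 0.367, and G goes from 38.5% there to 35.3% at 6.00 d.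

(The runs were computed for substances that don't exist; noise was put on by code.)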